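**Retrosynthetic overview**
1. Target 10 ⇐ tert-butyl ester 8 (silyl-triflate ester cleavage) ⇐ (13Z)-16-hydroxy ester 7 (O-acetylation).
2. 7 ⇐ 3,6-dihydro-1,2-dioxine 5 (methanolysis, Me2S) ⇐ [4+2] cycloaddition of singlet oxygen to vinylketene silyl acetal 4. This is the key step: it forms the C16–O bond, and the six-membered peroxide ring holds C15 and C16 cis, which is the 13Z alkene.
3. 4 ⇐ tert-butyl copalate 2 (γ-deprotonation of the C16 methyl syn to the ester, O-silylation) ⇐ (−)-copalic acid 1.
4. Rings A and B and the stereocentres C5, C9, C10 come intact with 1 (the target is an ent-labdane, 5R,9R,10R). The only ring formed in the route is the transient 1,2-dioxine of step 3.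

Assumption: (−)-copalic acid, the main diterpene acid of commercial copaiba oleoresin and a catalogue compound, is taken as the purchasable starting material; labdane numbering is used (C15 = carboxyl carbon, C16 = the carbon on C13).

Step 1
Reactants: 1 (−)-copalic acid [(13E)-ent-labda-8(17),13-dien-15-oic acid, 5R,9R,10R]
Product: 2 tert-butyl (13E)-ent-labda-8(17),13-dien-15-oate
Conditions: Cl3CC(=NH)OtBu (2 equiv), CH2Cl2/cyclohexane, 25 °C
Reagents that add atoms: tert-butyl 2,2,2-trichloroacetimidate, CC(C)(C)OC(=N)C(Cl)(Cl)Cl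
Why: Trichloroacetimidate O-tert-butylation needs no added acid (the carboxylic acid protonates the imidate), so the 8(17)-alkene is not isomerised, and it installs a bulky ester that suppresses later lactonisation and can be removed without hydrolysing an acetate; no stereocentre is touched.

Step 2
Reactants: 2 tert-butyl (13E)-ent-labda-8(17),13-dien-15-oate
Product: 4 15-tert-butoxy-15-(trimethylsilyloxy)-ent-labda-8(17),13(16),14-triene, via lithium dienolate 3 (not isolated)
Conditions: LiN(iPr)2 (1.2 equiv), THF, −78 °C; then Me3SiCl, −78 → 25 °C; pentane, filtration, used crude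
Reagents that add atoms: chlorotrimethylsilane, C[Si](C)(C)Cl
Why: Kinetic vinylogous enolisation removes a proton from the C16 methyl group, which lies syn to the ester carbonyl in the 13E enoate (lithium-directed γ-deprotonation), and O-silylation of the dienolate gives the 1,1-dioxygenated 1,3-diene; no stereocentre is formed or touched.

Step 3
Reactants: 4 15-tert-butoxy-15-(trimethylsilyloxy)-ent-labda-8(17),13(16),14-triene
Product: 7 tert-butyl (13Z)-16-hydroxy-ent-labda-8(17),13-dien-15-oate, via endoperoxide 5 (not isolated), via hydroperoxide 6 (not isolated)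
Conditions: O2, hν (visible), 5,10,15,20-tetraphenylporphyrin (cat.), CH2Cl2, −78 °C; then MeOH, Me2S, −78 → 25 °C
Reagents that add atoms: dioxygen (as singlet oxygen), O=O
Why: Hetero-Diels–Alder ([4+2]) addition of singlet oxygen to the cisoid, electron-rich diene (much faster than ene attack on the isolated 8(17)-alkene) closes a six-membered peroxide ring across C15 and C16, which fixes these carbons cis, so that methanolytic collapse of the peroxy ortho ester (the mode known from photooxygenation of 2-silyloxyfurans) and Me2S reduction of the hydroperoxide give the 13Z hydroxy ester; the only new stereocentre (C15 of 5) is transient.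

Step 4
Reactants: 7 tert-butyl (13Z)-16-hydroxy-ent-labda-8(17),13-dien-15-oate
Product: 8 tert-butyl (13Z)-16-acetoxy-ent-labda-8(17),13-dien-15-oate
Conditions: Ac2O, pyridine, DMAP (cat.), CH2Cl2, 0 °C
Reagents that add atoms: acetic anhydride, CC(=O)OC(C)=O
Why: DMAP-catalysed O-acetylation of the primary allylic alcohol is far faster than attack of that alcohol on the hindered tert-butyl ester, so the open-chain 13Z acetate forms without butenolide formation or change at C5, C9, C10.

Step 5
Reactants: 8 tert-butyl (13Z)-16-acetoxy-ent-labda-8(17),13-dien-15-oate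
Product: 10 (13Z)-16-acetoxy-ent-labda-8(17),13-dien-15-oic acid (target), via trimethylsilyl ester 9 (not isolated)
Conditions: Me3SiOTf, 2,6-lutidine, CH2Cl2, 0 °C; then aq. NaH2PO4
Reagents that add atoms: none
Why: Silyl-triflate cleavage of the tert-butyl ester (carbonyl O-silylation, loss of isobutene to the lutidine buffer, hydrolysis of the silyl ester on work-up) frees the acid without protic acid or base, so the acetate, the 13Z enoate and the exocyclic alkene survive and the three bought stereocentres are unchanged.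

**Compound list**
1 | (−)-copalic acid, (13E)-ent-labda-8(17),13-dien-15-oic acid, (5R,9R,10R) | C=C1CC[C@@H]2C(C)(C)CCC[C@@]2(C)[C@@H]1CC/C(C)=C/C(=O)O | starting material
2 | tert-butyl (13E)-ent-labda-8(17),13-dien-15-oate | C=C1CC[C@@H]2C(C)(C)CCC[C@@]2(C)[C@@H]1CC/C(C)=C/C(=O)OC(C)(C)C | intermediate
3 | lithium 15-tert-butoxy-ent-labda-8(17),13(16),14-trien-15-olate (dienolate of 2) | C=C1CC[C@@H]2C(C)(C)CCC[C@@]2(C)[C@@H]1CCC(=C)C=C(OC(C)(C)C)[O-].[Li+] | intermediate
4 | 15-tert-butoxy-15-(trimethylsilyloxy)-ent-labda-8(17),13(16),14-triene (C14=C15 geometry not defined) | C=C1CC[C@@H]2C(C)(C)CCC[C@@]2(C)[C@@H]1CCC(=C)C=C(OC(C)(C)C)O[Si](C)(C)C | intermediate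
5 | 3-tert-butoxy-3-(trimethylsilyloxy)-5-{2-[(1R,4aR,8aR)-5,5,8a-trimethyl-2-methylidenedecahydronaphthalen-1-yl]ethyl}-3,6-dihydro-1,2-dioxine (O–O bridge from C15 to C16; both C15 epimers) | C=C1CC[C@@H]2C(C)(C)CCC[C@@]2(C)[C@@H]1CCC1=CC(OC(C)(C)C)(O[Si](C)(C)C)OOC1 | intermediate
6 | tert-butyl (13Z)-16-hydroperoxy-ent-labda-8(17),13-dien-15-oate | C=C1CC[C@@H]2C(C)(C)CCC[C@@]2(C)[C@@H]1CC/C(=C/C(=O)OC(C)(C)C)COO | intermediate
7 | tert-butyl (13Z)-16-hydroxy-ent-labda-8(17),13-dien-15-oate | C=C1CC[C@@H]2C(C)(C)CCC[C@@]2(C)[C@@H]1CC/C(=C/C(=O)OC(C)(C)C)CO | intermediate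
8 | tert-butyl (13Z)-16-acetoxy-ent-labda-8(17),13-dien-15-oate | C=C1CC[C@@H]2C(C)(C)CCC[C@@]2(C)[C@@H]1CC/C(=C/C(=O)OC(C)(C)C)COC(C)=O | intermediate
9 | trimethylsilyl (13Z)-16-acetoxy-ent-labda-8(17),13-dien-15-oate | C=C1CC[C@@H]2C(C)(C)CCC[C@@]2(C)[C@@H]1CC/C(=C/C(=O)O[Si](C)(C)C)COC(C)=O | intermediate
10 | (13Z)-16-acetoxy-ent-labda-8(17),13-dien-15-oic acid, (5R,9R,10R) (CNP0398954.1) | C=C1CC[C@@H]2C(C)(C)CCC[C@@]2(C)[C@@H]1CC/C(=C/C(=O)O)COC(C)=O | target

**Total step count:** 5. **Longest linear sequence:** 5 steps (1 → 10).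

**Steps most likely to fail**

Step 3 is the main risk: the [4+2] addition to an acyclic vinylketene silyl acetal rests on analogy with 2-silyloxyfurans and 1-alkoxydienes, and ene or [2+2] attack of singlet oxygen at the ketene acetal would divert material. The fallback sets out from 4 and comes back at 8. The silyl ketene acetal is brominated at the γ-carbon with N-bromosuccinimide in THF at −78 °C (vinylogous electrophilic substitution from the cisoid diene). This should give mainly tert-butyl (13Z)-16-bromo-ent-labda-8(17),13-dien-15-oate F1 beside its isomer tert-butyl (13E)-16-bromo-ent-labda-8(17),13-dien-15-oate F2, which is removed by chromatography. Displacement of the allylic bromide of F1 with CsOAc in DMF at 25 °C gives acetate 8 directly, replacing steps 3 and 4.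

Step 2 carries three risks: the site of deprotonation, C- versus O-silylation, and the moisture sensitivity of 4. The fallback sets out from 2 and comes back at 7. The lithium dienolate 3 is trapped at carbon with PhSeBr (THF, −78 °C) to give tert-butyl 14-(phenylselanyl)-ent-labda-8(17),13(16)-dien-15-oate F3. H2O2/pyridine in CH2Cl2 at 0 °C oxidises it to tert-butyl 14-(phenylseleninyl)-ent-labda-8(17),13(16)-dien-15-oate F4. Its [2,3]-sigmatropic rearrangement gives the selenenate tert-butyl (13E)-16-(phenylselanyloxy)-ent-labda-8(17),13-dien-15-oate F5 and, after hydrolysis, tert-butyl (13E)-16-hydroxy-ent-labda-8(17),13-dien-15-oate F6. This shift places the ester trans to the new CH2OH, so the geometry must then be corrected: irradiation with catalytic PhSSPh in benzene equilibrates the 13E and 13Z isomers, 7 is separated and F6 is recycled.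

Step 5 must cleave an ester next to an acid-sensitive exocyclic alkene and an allylic acetate. The fallback sets out from 7 and comes back at 10. Alcohol 7 is lactonised with K2CO3 in MeOH to ent-labda-8(17),13-dien-15,16-olide F7. One equivalent of KOH in MeOH/H2O opens it to potassium (13Z)-16-hydroxy-ent-labda-8(17),13-dien-15-oate F8, which is dried and deprotonated with KN(SiMe3)2 in THF/DMF at −78 °C to dipotassium (13Z)-16-oxido-ent-labda-8(17),13-dien-15-oate F9. One equivalent of Ac2O acetylates the alkoxide to potassium (13Z)-16-acetoxy-ent-labda-8(17),13-dien-15-oate F10. Cold acidification to pH 4 with aq. H3PO4 gives 10 without a free hydroxy acid ever being present to relactonise.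

**Further compounds**
F1 | step 3 | tert-butyl (13Z)-16-bromo-ent-labda-8(17),13-dien-15-oate | C=C1CC[C@@H]2C(C)(C)CCC[C@@]2(C)[C@@H]1CC/C(=C/C(=O)OC(C)(C)C)CBr
F2 | step 3 | tert-butyl (13E)-16-bromo-ent-labda-8(17),13-dien-15-oate | C=C1CC[C@@H]2C(C)(C)CCC[C@@]2(C)[C@@H]1CC/C(=C\C(=O)OC(C)(C)C)CBr
F3 | step 2 | tert-butyl 14-(phenylselanyl)-ent-labda-8(17),13(16)-dien-15-oate | C=C1CC[C@@H]2C(C)(C)CCC[C@@]2(C)[C@@H]1CCC(=C)C([Se]c1ccccc1)C(=O)OC(C)(C)C
F4 | step 2 | tert-butyl 14-(phenylseleninyl)-ent-labda-8(17),13(16)-dien-15-oate | C=C1CC[C@@H]2C(C)(C)CCC[C@@]2(C)[C@@H]1CCC(=C)C([Se](=O)c1ccccc1)C(=O)OC(C)(C)C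
F5 | step 2 | tert-butyl (13E)-16-(phenylselanyloxy)-ent-labda-8(17),13-dien-15-oate | C=C1CC[C@@H]2C(C)(C)CCC[C@@]2(C)[C@@H]1CC/C(=C\C(=O)OC(C)(C)C)CO[Se]c1ccccc1
F6 | step 2 | tert-butyl (13E)-16-hydroxy-ent-labda-8(17),13-dien-15-oate | C=C1CC[C@@H]2C(C)(C)CCC[C@@]2(C)[C@@H]1CC/C(=C\C(=O)OC(C)(C)C)CO
F7 | step 5 | ent-labda-8(17),13-dien-15,16-olide | C=C1CC[C@@H]2C(C)(C)CCC[C@@]2(C)[C@@H]1CCC1=CC(=O)OC1
F8 | step 5 | potassium (13Z)-16-hydroxy-ent-labda-8(17),13-dien-15-oate | C=C1CC[C@@H]2C(C)(C)CCC[C@@]2(C)[C@@H]1CC/C(=C/C(=O)[O-])CO.[K+]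
F9 | step 5 | dipotassium (13Z)-16-oxido-ent-labda-8(17),13-dien-15-oate | C=C1CC[C@@H]2C(C)(C)CCC[C@@]2(C)[C@@H]1CC/C(=C/C(=O)[O-])C[O-].[K+].[K+]
F10 | step 5 | potassium (13Z)-16-acetoxy-ent-labda-8(17),13-dien-15-oate | C=C1CC[C@@H]2C(C)(C)CCC[C@@]2(C)[C@@H]1CC/C(=C/C(=O)[O-])COC(C)=O.[K+]
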